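**Retrosynthetic overview**

1. The target is a linear hexamer without stereocentres, A–CH2–B–CH2–C–CH2–D–CH2–E–CH2–F (ring A = butyrylfilicinic acid, rings B to E = butyrylphloroglucinol, ring F = 3-methylbutyrylphloroglucinol). All six rings are bought as phloroglucinol (1) or 2-methylphloroglucinol (8), so no ring is formed in the route; only the five CH2 bridges are made, in the order A–B, F–E, C–D, D–E and last B–C.
2. Last disconnection, copying the presumed biosynthetic methylene bridging: the bond from the bridging CH2 on ring B to the ring-C carbon. This gives dimer Mannich base 7 (latent ring-B ortho-quinone methide) and unprotected tetramer 18.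
3. Enabling feature: this CH2 is a 2,6-dihydroxybenzylic carbon of ring B (an OH on each neighbouring ring carbon), so 1,4-elimination of a leaving group from it gives an ortho-quinone methide. Its partner is the only unsubstituted ring carbon of rings C to F, ortho to two OH groups and para to the third.
4. 7 comes from ring-A Mannich base 4 and monomer 2, followed by a Mannich reaction. 18 comes from dimer Mannich base 13 (rings F and E) and the symmetric dimer 16 (rings C and D, from 2 and CH2O).
5. No protecting group is used; the key step gives the target directly.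

Key step: step 12

Assumption: all rings are written in the tautomeric forms of the target drawing (ring A as the enolised 4,4-dimethyl triketone, rings B to F as triphenols), and the Mannich bases are written neutral although they should exist as internal salts.

**Route**

Step 1
Reactants: 1 phloroglucinol
Product: 2 butyrylphloroglucinol, 1-(2,4,6-trihydroxyphenyl)butan-1-one
Conditions: butyryl chloride (1.0 equiv), AlCl3 (3.5 equiv), PhNO2/CH2Cl2, 0 to 45 °C; then ice/1 M HCl
Reagents that add atoms: butyryl chloride, CCCC(=O)Cl
Why: Friedel–Crafts C-acylation of the electron-rich triphenol, in which the first acyl group deactivates the ring so that one equivalent of acid chloride should stop at the monoketone.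

Step 2
Reactants: 2 butyrylphloroglucinol
Product: 3 butyrylfilicinic acid, 2-butanoyl-3,5-dihydroxy-4,4-dimethylcyclohexa-2,5-dien-1-one
Conditions: NaOMe (3.0 equiv), MeI (2.2 equiv), MeOH, 0 °C to rt; then 1 M HCl
Reagents that add atoms: iodomethane (two equivalents), CI
Why: Dearomatising geminal C-methylation of the phloroglucinol polyanion (the classical acylfilicinic acid preparation), in which the second methyl group enters at the already methylated carbon and locks the ring as the strongly acidic 4,4-dimethyl triketone enol, which should be separable from aromatic mono- and dimethyl by-products by bicarbonate extraction.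

Step 3
Reactants: 3 butyrylfilicinic acid
Product: 4 ring-A Mannich base, 2-butanoyl-6-[(dimethylamino)methyl]-3,5-dihydroxy-4,4-dimethylcyclohexa-2,5-dien-1-one
Conditions: Me2N=CH2+ I− (1.2 equiv), Et3N (1.0 equiv), CH2Cl2, −20 to 0 °C (3 added to the iminium salt)
Reagents that add atoms: Eschenmoser's salt (N,N-dimethylmethylideneammonium iodide), C=[N+](C)C.[I-]
Why: Mannich aminomethylation by a preformed iminium salt at the only C–H of the vinylogous acid (the ring carbon between the two enolised carbonyls), run cold and with inverse addition so that the zwitterionic product neither eliminates nor meets unreacted 3.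

Step 4
Reactants: 4 ring-A Mannich base; 2 butyrylphloroglucinol (4 equiv)
Product: 6 dimer AB-H: 2-butanoyl-6-[(3-butanoyl-2,4,6-trihydroxyphenyl)methyl]-3,5-dihydroxy-4,4-dimethylcyclohexa-2,5-dien-1-one, via ring-A methylidene triketone 5 (not isolated)
Conditions: 1,4-dioxane, 60 °C, N2 stream
Reagents that add atoms: none
Why: Thermal 1,4-elimination of Me2NH (retro-aza-Michael) releases the methylidene triketone 5, which is trapped in a Michael/Friedel–Crafts C-alkylation by one of the two equivalent free carbons of 2, the excess of 2 holding the reaction at single alkylation.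

Step 5
Reactants: 6 dimer AB-H
Product: 7 dimer AB Mannich base: 2-butanoyl-6-({3-butanoyl-5-[(dimethylamino)methyl]-2,4,6-trihydroxyphenyl}methyl)-3,5-dihydroxy-4,4-dimethylcyclohexa-2,5-dien-1-one
Conditions: Me2N=CH2+ I− (1.1 equiv), Et3N (2.0 equiv), CH2Cl2/MeCN, −10 to 20 °C
Reagents that add atoms: Eschenmoser's salt (N,N-dimethylmethylideneammonium iodide), C=[N+](C)C.[I-]
Why: Mannich reaction at the only ring C–H of 6 (on ring B, between two hydroxyls), so the aminomethyl group can enter at one site only.

Step 6
Reactants: 8 2-methylphloroglucinol (2,4,6-trihydroxytoluene)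
Product: 9 ring-F monomer, 1-(2,4,6-trihydroxy-3-methylphenyl)butan-1-one
Conditions: butyryl chloride (1.0 equiv), AlCl3 (3.5 equiv), PhNO2/CH2Cl2, 0 to 45 °C; then ice/1 M HCl
Reagents that add atoms: butyryl chloride, CCCC(=O)Cl
Why: Friedel–Crafts C-acylation at one of the two equivalent free ring carbons, with deactivation by the new ketone preventing a second acylation.

Step 7
Reactants: 9 ring-F monomer
Product: 10 ring-F Mannich base, 1-{3-[(dimethylamino)methyl]-2,4,6-trihydroxy-5-methylphenyl}butan-1-one
Conditions: Me2N=CH2+ I− (1.1 equiv), Et3N (1.0 equiv), CH2Cl2, 0 °C to rt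
Reagents that add atoms: Eschenmoser's salt (N,N-dimethylmethylideneammonium iodide), C=[N+](C)C.[I-]
Why: Mannich reaction at the single remaining ring C–H of 9.

Step 8
Reactants: 10 ring-F Mannich base; 2 butyrylphloroglucinol (4 equiv)
Product: 12 dimer FE-H: 1-{3-[(3-butanoyl-2,4,6-trihydroxyphenyl)methyl]-2,4,6-trihydroxy-5-methylphenyl}butan-1-one, via ring-F quinone methide 11 (not isolated)
Conditions: 1,4-dioxane, 90 °C, N2 stream
Reagents that add atoms: none
Why: Thermal loss of Me2NH from the phenolic Mannich base gives ortho-quinone methide 11, which undergoes Michael-type Friedel–Crafts C-alkylation by a free carbon of 2, excess 2 suppressing double alkylation.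

Step 9
Reactants: 12 dimer FE-H
Product: 13 dimer FE Mannich base: 1-{3-({3-butanoyl-5-[(dimethylamino)methyl]-2,4,6-trihydroxyphenyl}methyl)-2,4,6-trihydroxy-5-methylphenyl}butan-1-one
Conditions: Me2N=CH2+ I− (1.1 equiv), Et3N (1.0 equiv), CH2Cl2/MeCN, 0 °C to rt
Reagents that add atoms: Eschenmoser's salt (N,N-dimethylmethylideneammonium iodide), C=[N+](C)C.[I-]
Why: Mannich reaction at the only ring C–H of 12 (ring E), ring F being fully substituted.

Step 10
Reactants: 2 butyrylphloroglucinol (4 equiv relative to CH2O)
Product: 16 dimer CD: bis(3-butanoyl-2,4,6-trihydroxyphenyl)methane, via hydroxymethyl monomer 14 (not isolated), via monomer quinone methide 15 (not isolated)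
Conditions: 37% aq. CH2O (0.25 equiv), 1% aq. KOH, N2, 0 °C to rt; then 1 M HCl
Reagents that add atoms: formaldehyde, C=O
Why: Base-mediated hydroxymethylation (Lederer–Manasse reaction) followed by loss of hydroxide to the ortho-quinone methide and Michael addition of a second phenolate, with the large excess of 2 over formaldehyde favouring the dimer over higher oligomers.

Step 11
Reactants: 13 dimer FE Mannich base; 16 dimer CD (3 equiv)
Product: 18 tetramer CDEF-H: 1-(3-{[3-butanoyl-5-({3-butanoyl-5-[(3-butanoyl-2,4,6-trihydroxy-5-methylphenyl)methyl]-2,4,6-trihydroxyphenyl}methyl)-2,4,6-trihydroxyphenyl]methyl}-2,4,6-trihydroxyphenyl)butan-1-one, via ring-E quinone methide 17 (not isolated)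
Conditions: 1,4-dioxane, 90 °C, N2 stream
Reagents that add atoms: none
Why: Mannich-base-derived ortho-quinone methide C-alkylation at one of the two equivalent free carbons of the symmetric dimer 16, whose excess (recoverable) should keep the reaction at single alkylation.

Step 12
Reactants: 7 dimer AB Mannich base (1.2 equiv); 18 tetramer CDEF-H (1.0 equiv)
Product: 20 target hexamer CNP0309827.0, via ring-B quinone methide 19 (not isolated)
Conditions: 1,4-dioxane, 80–90 °C, N2 stream
Reagents that add atoms: none
Why: Heating the internal salt 7 expels Me2NH by 1,4-elimination (E1cB through the ring-B phenolate) to give ortho-quinone methide 19, whose exocyclic CH2 is attacked by the free ring-C carbon of 18 in a Michael-type Friedel–Crafts C-alkylation, and a proton shift re-aromatises rings B and C. The closest known reaction type is the methylene bridging of acylphloroglucinols through ortho-quinone methides released from phenolic Mannich bases, the laboratory counterpart of the presumed biosynthetic bridging. The step closes no ring and creates no stereocentre. It needs site selectivity and cross-coupling over homo-coupling: 18 has a single ring C–H (ortho to two OH, para to one) and 7 has none, so only one C–C bond can form and 19 cannot C-alkylate its own precursor, while any O-alkylation is reversible and should drain to the C-alkylated product. It also needs the four bridges already present to stay in place, which the base-free medium, the moderate temperature and the removal of Me2NH in the nitrogen stream are chosen to secure. One operation thus joins an unprotected two-ring fragment and an unprotected four-ring fragment into the complete hexamer.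

**Compound list**

1 | phloroglucinol | Oc1cc(O)cc(O)c1 | starting material
2 | butyrylphloroglucinol, 1-(2,4,6-trihydroxyphenyl)butan-1-one | CCCC(=O)c1c(O)cc(O)cc1O | intermediate
3 | butyrylfilicinic acid | CCCC(=O)C1=C(O)C(C)(C)C(O)=CC1=O | intermediate
4 | ring-A Mannich base | CCCC(=O)C1=C(O)C(C)(C)C(O)=C(CN(C)C)C1=O | intermediate
5 | ring-A methylidene triketone | CCCC(=O)C1=C(O)C(C)(C)C(=O)C(=C)C1=O | intermediate (not isolated)
6 | dimer AB-H | CCCC(=O)C1=C(O)C(C)(C)C(O)=C(Cc2c(O)cc(O)c(C(=O)CCC)c2O)C1=O | intermediate
7 | dimer AB Mannich base | CCCC(=O)C1=C(O)C(C)(C)C(O)=C(Cc2c(O)c(CN(C)C)c(O)c(C(=O)CCC)c2O)C1=O | intermediate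
8 | 2-methylphloroglucinol (2,4,6-trihydroxytoluene) | Cc1c(O)cc(O)cc1O | starting material
9 | ring-F monomer, 1-(2,4,6-trihydroxy-3-methylphenyl)butan-1-one | CCCC(=O)c1c(O)cc(O)c(C)c1O | intermediate
10 | ring-F Mannich base | CCCC(=O)c1c(O)c(CN(C)C)c(O)c(C)c1O | intermediate
11 | ring-F ortho-quinone methide | CCCC(=O)C1=C(O)C(C)=C(O)C(=C)C1=O | intermediate (not isolated)
12 | dimer FE-H | CCCC(=O)c1c(O)c(Cc2c(O)cc(O)c(C(=O)CCC)c2O)c(O)c(C)c1O | intermediate
13 | dimer FE Mannich base | CCCC(=O)c1c(O)c(Cc2c(O)c(CN(C)C)c(O)c(C(=O)CCC)c2O)c(O)c(C)c1O | intermediate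
14 | hydroxymethyl monomer, 1-[2,4,6-trihydroxy-3-(hydroxymethyl)phenyl]butan-1-one | CCCC(=O)c1c(O)cc(O)c(CO)c1O | intermediate (not isolated)
15 | monomer ortho-quinone methide | CCCC(=O)C1=C(O)C=C(O)C(=C)C1=O | intermediate (not isolated)
16 | dimer CD, bis(3-butanoyl-2,4,6-trihydroxyphenyl)methane | CCCC(=O)c1c(O)cc(O)c(Cc2c(O)cc(O)c(C(=O)CCC)c2O)c1O | intermediate
17 | ring-E ortho-quinone methide of dimer FE | CCCC(=O)c1c(O)c(CC2=C(O)C(C(=O)CCC)=C(O)C(=C)C2=O)c(O)c(C)c1O | intermediate (not isolated)
18 | tetramer CDEF-H | CCCC(=O)c1c(O)cc(O)c(Cc2c(O)c(Cc3c(O)c(Cc4c(O)c(C)c(O)c(C(=O)CCC)c4O)c(O)c(C(=O)CCC)c3O)c(O)c(C(=O)CCC)c2O)c1O | intermediate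
19 | ring-B ortho-quinone methide of dimer AB | CCCC(=O)C1=C(O)C(C)(C)C(O)=C(CC2=C(O)C(C(=O)CCC)=C(O)C(=C)C2=O)C1=O | intermediate (not isolated)
20 | target hexamer CNP0309827.0 | CCCC(=O)C1=C(O)C(C)(C)C(O)=C(Cc2c(O)c(Cc3c(O)c(Cc4c(O)c(Cc5c(O)c(Cc6c(O)c(C)c(O)c(C(=O)CCC)c6O)c(O)c(C(=O)CCC)c5O)c(O)c(C(=O)CCC)c4O)c(O)c(C(=O)CCC)c3O)c(O)c(C(=O)CCC)c2O)C1=O | target

**Step count and risks**

Total step count: 12. Longest linear sequence: 6 steps (steps 1, 2, 3, 4, 5, 12; equally steps 6, 7, 8, 9, 11, 12).

Steps most likely to fail:

1. Step 12. The quinone methide 19 may be consumed by self-condensation before the hindered, poorly soluble tetramer traps it. The bridges already present may also exchange by amine- and heat-induced retro-Michael cleavage, most readily at the bridge next to ring A, which would scramble the chain lengths. Fallback: the roles of the fragments are exchanged. It sets out from 18, which is aminomethylated at its single free ring carbon with Eschenmoser's salt and Et3N to give the tetramer Mannich base F1. Heating F1 in dioxane with an excess of the small, soluble and recoverable dimer 6 should release the ring-C quinone methide F2 (not isolated). F2 is trapped at the only free carbon of 6 (ring B), and the route is rejoined at 20. The excess of the smaller nucleophile should allow a lower temperature and a shorter heating time, and the fragment carrying the fragile ring-A bridge is then no longer the one that has to be activated.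

2. Step 2. Methylation may run past or short of the geminal stage, or lose site control by entering at the second free ring carbon, giving mixtures that are hard to separate. Fallback: it sets out from 1, which is diacetylated (Ac2O, BF3·OEt2) to 2,4-diacetylphloroglucinol F3. With only one free ring carbon left, MeI/NaOMe can place both methyl groups only there, giving 2,4-diacetylfilicinic acid F4. Acid-mediated retro-Claisen deacetylation (aqueous H2SO4, heat) should give filicinic acid F5. Mono-C-butyrylation of F5 (butyryl chloride, AlCl3) at one of its two equivalent carbons rejoins the route at 3.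

3. Step 11. Both free carbons of the two-ended dimer 16 may be alkylated, and its central bridge may exchange, so that tetramer, hexamer and scrambled oligomers form together. Fallback: the chain is grown one ring at a time with the cheap monomer instead of the dimer. It sets out from 13, which is heated with a large excess of 2 (through the same quinone methide 17) to give the trimer FED-H F6. A Mannich reaction at its single free carbon gives the trimer Mannich base F7. Heating F7 with excess 2 should pass through the ring-D quinone methide F8 (not isolated) and rejoin the route at 18, bypassing 16 and step 10.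

**Further compounds**

F1 | step 12 | tetramer CDEF Mannich base | CCCC(=O)c1c(O)c(CN(C)C)c(O)c(Cc2c(O)c(Cc3c(O)c(Cc4c(O)c(C)c(O)c(C(=O)CCC)c4O)c(O)c(C(=O)CCC)c3O)c(O)c(C(=O)CCC)c2O)c1O
F2 | step 12 | ring-C ortho-quinone methide of the tetramer | CCCC(=O)C1=C(O)C(Cc2c(O)c(Cc3c(O)c(Cc4c(O)c(C)c(O)c(C(=O)CCC)c4O)c(O)c(C(=O)CCC)c3O)c(O)c(C(=O)CCC)c2O)=C(O)C(=C)C1=O
F3 | step 2 | 2,4-diacetylphloroglucinol | CC(=O)c1c(O)cc(O)c(C(C)=O)c1O
F4 | step 2 | 2,4-diacetylfilicinic acid | CC(=O)C1=C(O)C(C)(C)C(O)=C(C(C)=O)C1=O
F5 | step 2 | filicinic acid | CC1(C)C(O)=CC(=O)C=C1O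
F6 | step 11 | trimer FED-H | CCCC(=O)c1c(O)cc(O)c(Cc2c(O)c(Cc3c(O)c(C)c(O)c(C(=O)CCC)c3O)c(O)c(C(=O)CCC)c2O)c1O
F7 | step 11 | trimer FED Mannich base | CCCC(=O)c1c(O)c(CN(C)C)c(O)c(Cc2c(O)c(Cc3c(O)c(C)c(O)c(C(=O)CCC)c3O)c(O)c(C(=O)CCC)c2O)c1O
F8 | step 11 | ring-D ortho-quinone methide of the trimer | CCCC(=O)C1=C(O)C(Cc2c(O)c(Cc3c(O)c(C)c(O)c(C(=O)CCC)c3O)c(O)c(C(=O)CCC)c2O)=C(O)C(=C)C1=O
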